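**Retrosynthetic overview**
1. Target ⇒ five-fold MOM removal ⇒ protected chalcone; the cinnamoyl unit is put on ring A last, by directed lithiation and acylation with an E-cinnamoyl Weinreb amide.
2. All-cis 2,4,6-trisubstituted oxane ⇒ 4,6-cis δ-lactone: the C2 aryl comes from an aryllithium, the C2 hydrogen from axial hydride delivery to the oxocarbenium ion.
3. Key disconnection C4–C5: the β-carbon of a ring A cinnamaldehyde, turned nucleophilic as a carbene-bound homoenolate, opens an (S)-terminal epoxide at CH2, and the freed alkoxide closes the lactone in the same step.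
4. Enal from 5-methoxyresorcinol (2 steps); epoxide from 1-bromo-4-(methoxymethoxy)benzene (3 steps, hydrolytic kinetic resolution).
5. Ring order: the three benzene rings are bought; the only ring built is the pyranone (key step), which is then reduced to the oxane.

MOMO = methoxymethoxy (OCH2OCH3); ring A = the trioxygenated benzene ring.
Assumption: the triazolium catalyst enantiomer is taken to be the one that delivers the epoxide to the enal face that gives (4R).

**Step 1**
Reactants: 1 5-methoxyresorcinol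
Product: 2 1-methoxy-3,5-bis(MOMO)benzene
Conditions: MOMCl (2.5 equiv), iPr2NEt (3 equiv), CH2Cl2, 0 °C → rt
Reagents that add atoms: chloromethyl methyl ether, COCCl
Why: Williamson-type O-alkylation of both phenols (MOM protection) gives ethers that survive organolithiums and later direct metalation; no stereocentre.

**Step 2**
Reactants: 2 1-methoxy-3,5-bis(MOMO)benzene; 3 (E)-3-(dimethylamino)prop-2-enal
Product: 6 (E)-3-[4-methoxy-2,6-bis(MOMO)phenyl]prop-2-enal, via aryllithium 4 (not isolated), via lithium alkoxide adduct 5 (not isolated)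
Conditions: n-BuLi (1.1 equiv), TMEDA, THF, 0 °C; then 3, −78 → 0 °C; then 1 M HCl, 0 °C, 15 min
Reagents that add atoms: water, O
Why: Directed ortho-metalation occurs at the C–H flanked by the two chelating OMOM groups, and 1,2-addition to the vinylogous formamide followed by acid-induced loss of dimethylamine (vinylogous formylation) gives the thermodynamic E-enal.

**Step 3**
Reactants: 7 1-bromo-4-(MOMO)benzene; 8 but-3-en-1-ylmagnesium bromide
Product: 9 1-(but-3-en-1-yl)-4-(MOMO)benzene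
Conditions: Pd(dppf)Cl2 (2 mol %), THF, 50 °C
Reagents that add atoms: none
Why: Kumada–Corriu coupling; the wide-bite-angle dppf ligand makes reductive elimination faster than β-hydride elimination of the primary alkyl group.

**Step 4**
Reactants: 9 1-(but-3-en-1-yl)-4-(MOMO)benzene
Product: 10 rac-2-{2-[4-(MOMO)phenyl]ethyl}oxirane
Conditions: mCPBA (1.3 equiv), NaHCO3, CH2Cl2, 0 °C → rt
Reagents that add atoms: 3-chloroperoxybenzoic acid, OOC(=O)c1cccc(Cl)c1
Why: Prilezhaev epoxidation of the isolated terminal alkene; the bicarbonate buffer protects the MOM ether; the product is racemic.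

**Step 5**
Reactants: 10 rac-2-{2-[4-(MOMO)phenyl]ethyl}oxirane
Product: 11 (S)-2-{2-[4-(MOMO)phenyl]ethyl}oxirane
Conditions: (S,S)-(salen)Co(OAc) (0.5 mol %; salen = N,N'-bis(3,5-di-tert-butylsalicylidene)cyclohexane-1,2-diaminate), H2O (0.55 equiv), THF, 0 °C → rt
Reagents that add atoms: none
Why: Jacobsen hydrolytic kinetic resolution; this catalyst enantiomer hydrolyses the R epoxide and leaves the S epoxide in >99% ee, which fixes the future C6 centre.

**Step 6**
Reactants: 6 (E)-3-[4-methoxy-2,6-bis(MOMO)phenyl]prop-2-enal; 11 (S)-2-{2-[4-(MOMO)phenyl]ethyl}oxirane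
Product: 12 (4R,6S)-4-[4-methoxy-2,6-bis(MOMO)phenyl]-6-{2-[4-(MOMO)phenyl]ethyl}oxan-2-one
Conditions: cis-2-mesityl-5a,10b-dihydro-4H,6H-indeno[2,1-b][1,2,4]triazolo[4,3-d][1,4]oxazin-2-ium chloride (15 mol %; of the enantiomeric series that gives 4R), DBU (15 mol %), Mg(OtBu)2 (20 mol %), 4 Å MS, THF, 40 °C; 6 added over 6 h to 11 (2 equiv)
Reagents that add atoms: none
Why: Proposed new method: the triazolylidene adds to the enal to give the extended Breslow (homoenolate) intermediate, whose β-carbon is an enaminol-type nucleophile that opens the magnesium-activated terminal epoxide by SN2 attack at CH2 (C4–C5 bond between two natively electrophilic carbons), after which the magnesium alkoxide lactonizes onto the acyl azolium and frees the carbene; C4 is set by the aminoindanol catalyst shielding one face of the homoenolate and C6 is carried over untouched from 11, so any minor isomer is a separable trans diastereomer; the closest known reaction types are carbene homoenolate annulations of enals with aldehydes, imines and nitroalkenes under Lewis-acid co-catalysis, carbene/palladium homoenolate additions to vinyl-epoxide-derived electrophiles that end in alkoxide lactonization, and enamine alkylation by epoxides.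

**Step 7**
Reactants: 12 (4R,6S)-lactone; 7 1-bromo-4-(MOMO)benzene
Product: 15 (4R,6S)-4-[4-methoxy-2,6-bis(MOMO)phenyl]-2-[4-(MOMO)phenyl]-6-{2-[4-(MOMO)phenyl]ethyl}oxan-2-ol (anomer mixture), via 4-(MOMO)phenyllithium 13 (not isolated), via lithium lactolate 14 (not isolated)
Conditions: 7 (1.3 equiv), n-BuLi (1.25 equiv), THF, −78 °C; then 12, −78 °C, 1 h; sat. aq. NH4Cl
Reagents that add atoms: none
Why: Bromine–lithium exchange followed by 1,2-addition of the aryllithium to the δ-lactone stops at the tetrahedral lithium lactolate at −78 °C, so no second addition occurs; C4 and C6 are untouched.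

**Step 8**
Reactants: 15 lactol
Product: 16 (2S,4R,6S)-4-[4-methoxy-2,6-bis(MOMO)phenyl]-2-[4-(MOMO)phenyl]-6-{2-[4-(MOMO)phenyl]ethyl}oxane (all-cis)
Conditions: Et3SiH (3 equiv), BF3·OEt2 (1.2 equiv), CH2Cl2/MeCN 1:1, −78 → −50 °C; sat. aq. NaHCO3
Reagents that add atoms: none
Why: Kishi-type reductive deoxygenation (ionic hydrogenation): the aryl-stabilised oxocarbenium ion forms already at −78 °C and takes hydride axially through a chair-like transition state with the C4 and C6 groups equatorial, which puts the C2 aryl equatorial and sets (2S), all-cis.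

**Step 9**
Reactants: 17 4-(MOMO)benzaldehyde; 18 diethyl {2-[methoxy(methyl)amino]-2-oxoethyl}phosphonate
Product: 20 (E)-N-methoxy-3-[4-(MOMO)phenyl]-N-methylprop-2-enamide, via sodium phosphonate carbanion 19 (not isolated)
Conditions: NaH (1.2 equiv), THF, 0 °C → rt
Reagents that add atoms: none
Why: Horner–Wadsworth–Emmons olefination with a stabilised phosphonate anion gives the E-alkene.

**Step 10**
Reactants: 16 all-cis oxane; 20 (E)-N-methoxy-3-[4-(MOMO)phenyl]-N-methylprop-2-enamide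
Product: 23 (E)-1-{6-methoxy-2,4-bis(MOMO)-3-[(2S,4R,6S)-2-[4-(MOMO)phenyl]-6-{2-[4-(MOMO)phenyl]ethyl}oxan-4-yl]phenyl}-3-[4-(MOMO)phenyl]prop-2-en-1-one, via ring A aryllithium 21 (not isolated), via tetrahedral lithium adduct 22 (not isolated)
Conditions: n-BuLi (1.1 equiv), TMEDA, THF, −20 → 0 °C; then 20 (1.5 equiv), −78 → 0 °C; sat. aq. NH4Cl
Reagents that add atoms: none
Why: Directed ortho-metalation takes the only C–H flanked by two oxygen directors (OMOM and OMe; the two such sites on ring A are equivalent), and Weinreb ketone synthesis by 1,2-addition gives a chelated adduct that releases the E-enone only on quench; no stereocentre is touched.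

**Step 11**
Reactants: 23 penta-MOM chalcone
Product: 24 (E)-1-{2,4-dihydroxy-3-[(2S,4R,6S)-2-(4-hydroxyphenyl)-6-[2-(4-hydroxyphenyl)ethyl]oxan-4-yl]-6-methoxyphenyl}-3-(4-hydroxyphenyl)prop-2-en-1-one
Conditions: 3 M aq. HCl/MeOH 1:10, 40 °C, 3 h
Reagents that add atoms: none
Why: Acid-catalysed acetal exchange moves all five MOM groups onto methanol while the methyl ether stays; the all-equatorial oxane is the thermodynamic isomer, so reversible benzylic ionization at C2 cannot erode configuration.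

**Compound list**
1 | 5-methoxyresorcinol | COc1cc(O)cc(O)c1 | starting material
2 | 1-methoxy-3,5-bis(MOMO)benzene | COCOc1cc(OC)cc(OCOC)c1 | intermediate
3 | (E)-3-(dimethylamino)prop-2-enal | CN(C)/C=C/C=O | starting material
4 | [4-methoxy-2,6-bis(MOMO)phenyl]lithium | [Li]c1c(OCOC)cc(OC)cc1OCOC | intermediate
5 | lithium (E)-3-(dimethylamino)-1-[4-methoxy-2,6-bis(MOMO)phenyl]prop-2-en-1-olate (racemic) | CN(C)/C=C/C(O[Li])c1c(OCOC)cc(OC)cc1OCOC | intermediate
6 | (E)-3-[4-methoxy-2,6-bis(MOMO)phenyl]prop-2-enal | COCOc1cc(OC)cc(OCOC)c1/C=C/C=O | intermediate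
7 | 1-bromo-4-(MOMO)benzene | COCOc1ccc(Br)cc1 | starting material
8 | but-3-en-1-ylmagnesium bromide | C=CCC[Mg]Br | starting material
9 | 1-(but-3-en-1-yl)-4-(MOMO)benzene | C=CCCc1ccc(OCOC)cc1 | intermediate
10 | rac-2-{2-[4-(MOMO)phenyl]ethyl}oxirane | COCOc1ccc(CCC2CO2)cc1 | intermediate
11 | (S)-2-{2-[4-(MOMO)phenyl]ethyl}oxirane | COCOc1ccc(CC[C@H]2CO2)cc1 | intermediate
12 | (4R,6S)-4-[4-methoxy-2,6-bis(MOMO)phenyl]-6-{2-[4-(MOMO)phenyl]ethyl}oxan-2-one (4,6-cis) | COc1cc(OCOC)c([C@@H]2C[C@H](CCc3ccc(OCOC)cc3)OC(=O)C2)c(OCOC)c1 | intermediate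
13 | [4-(MOMO)phenyl]lithium | [Li]c1ccc(OCOC)cc1 | intermediate
14 | lithium (4R,6S)-4-[4-methoxy-2,6-bis(MOMO)phenyl]-2-[4-(MOMO)phenyl]-6-{2-[4-(MOMO)phenyl]ethyl}oxan-2-olate | COc1cc(OCOC)c([C@@H]2C[C@H](CCc3ccc(OCOC)cc3)OC(O[Li])(c3ccc(OCOC)cc3)C2)c(OCOC)c1 | intermediate
15 | (4R,6S)-4-[4-methoxy-2,6-bis(MOMO)phenyl]-2-[4-(MOMO)phenyl]-6-{2-[4-(MOMO)phenyl]ethyl}oxan-2-ol (anomer mixture) | COc1cc(OCOC)c([C@@H]2C[C@H](CCc3ccc(OCOC)cc3)OC(O)(c3ccc(OCOC)cc3)C2)c(OCOC)c1 | intermediate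
16 | (2S,4R,6S)-4-[4-methoxy-2,6-bis(MOMO)phenyl]-2-[4-(MOMO)phenyl]-6-{2-[4-(MOMO)phenyl]ethyl}oxane (all-cis) | COc1cc(OCOC)c([C@@H]2C[C@H](CCc3ccc(OCOC)cc3)O[C@H](c3ccc(OCOC)cc3)C2)c(OCOC)c1 | intermediate
17 | 4-(MOMO)benzaldehyde | COCOc1ccc(C=O)cc1 | starting material
18 | diethyl {2-[methoxy(methyl)amino]-2-oxoethyl}phosphonate | CCOP(=O)(CC(=O)N(C)OC)OCC | starting material
19 | sodium salt of the carbanion of 18 | CCOP(=O)([CH-]C(=O)N(C)OC)OCC.[Na+] | intermediate
20 | (E)-N-methoxy-3-[4-(MOMO)phenyl]-N-methylprop-2-enamide | COCOc1ccc(/C=C/C(=O)N(C)OC)cc1 | intermediate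
21 | {6-methoxy-2,4-bis(MOMO)-3-[(2S,4R,6S)-2-[4-(MOMO)phenyl]-6-{2-[4-(MOMO)phenyl]ethyl}oxan-4-yl]phenyl}lithium | COc1cc(OCOC)c([C@@H]2C[C@H](CCc3ccc(OCOC)cc3)O[C@H](c3ccc(OCOC)cc3)C2)c(OCOC)c1[Li] | intermediate
22 | lithium (E)-1-[methoxy(methyl)amino]-1-{ring A aryl of 21}-3-[4-(MOMO)phenyl]prop-2-en-1-olate | COc1cc(OCOC)c([C@@H]2C[C@H](CCc3ccc(OCOC)cc3)O[C@H](c3ccc(OCOC)cc3)C2)c(OCOC)c1C(O[Li])(/C=C/c1ccc(OCOC)cc1)N(C)OC | intermediate
23 | (E)-1-{6-methoxy-2,4-bis(MOMO)-3-[(2S,4R,6S)-2-[4-(MOMO)phenyl]-6-{2-[4-(MOMO)phenyl]ethyl}oxan-4-yl]phenyl}-3-[4-(MOMO)phenyl]prop-2-en-1-one | COc1cc(OCOC)c([C@@H]2C[C@H](CCc3ccc(OCOC)cc3)O[C@H](c3ccc(OCOC)cc3)C2)c(OCOC)c1C(=O)/C=C/c1ccc(OCOC)cc1 | intermediate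
24 | (E)-1-{2,4-dihydroxy-3-[(2S,4R,6S)-2-(4-hydroxyphenyl)-6-[2-(4-hydroxyphenyl)ethyl]oxan-4-yl]-6-methoxyphenyl}-3-(4-hydroxyphenyl)prop-2-en-1-one | COc1cc(O)c([C@@H]2C[C@H](CCc3ccc(O)cc3)O[C@H](c3ccc(O)cc3)C2)c(O)c1C(=O)/C=C/c1ccc(O)cc1 | target

**Count and risks**
Total steps: 11. Longest linear sequence: 8 (steps 3, 4, 5, 6, 7, 8, 10, 11).

Most likely to fail, first: step 6. The homoenolate may be too weak a nucleophile for the epoxide, the free carbene may itself open the epoxide, or the enal may dimerize. The fallback sets out from 11 and 2 and comes back at 12. Epoxide 11 is opened at CH2 by lithiated ethyl propiolate with BF3·OEt2 at −78 °C to give ethyl (5S)-5-hydroxy-7-[4-(MOMO)phenyl]hept-2-ynoate F1. The lithium diarylcuprate made from aryllithium 4 (from 2) and CuBr·SMe2 then adds syn to the ynoate, and the resulting Z-hydroxy enoate lactonizes to (6S)-4-[4-methoxy-2,6-bis(MOMO)phenyl]-6-{2-[4-(MOMO)phenyl]ethyl}-5,6-dihydro-2H-pyran-2-one F2. Hydrogenation over palladium on carbon (Pd/C, H2, EtOAc) adds hydrogen to the face away from the C6 chain and gives the 4,6-cis lactone 12.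

Second: step 10. Metalation could compete at the positions ortho to the single OMOM groups or at the benzylic C2–H, and the hindered aryllithium could add 1,4. The fallback sets out from 16 and comes back at 23. NBS in MeCN at −20 °C brominates only the trioxygenated ring A to give {3-bromo-6... ring A bromide} (2S,4R,6S)-4-[3-bromo-4-methoxy-2,6-bis(MOMO)phenyl]-2-[4-(MOMO)phenyl]-6-{2-[4-(MOMO)phenyl]ethyl}oxane F3. Bromine–lithium exchange with n-BuLi at −78 °C (no deprotonation, site fixed by the bromine) and addition to amide 20 then give 23.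

Third: step 11. The acid may open the p-hydroxybenzylic ether to a methanol-trapped chain, or cyclize the 2'-hydroxychalcone to a flavanone. The fallback sets out from 16 and comes back at 24. Lithiation of 16 as in step 10 and quenching with N-methoxy-N-methylacetamide gives 1-{6-methoxy-2,4-bis(MOMO)-3-[(2S,4R,6S)-2-[4-(MOMO)phenyl]-6-{2-[4-(MOMO)phenyl]ethyl}oxan-4-yl]phenyl}ethan-1-one F4. The MOM groups are removed at this enone-free stage under non-solvolytic conditions (ZnBr2, n-PrSH, CH2Cl2, 0 °C) to give 1-{2,4-dihydroxy-3-[(2S,4R,6S)-2-(4-hydroxyphenyl)-6-[2-(4-hydroxyphenyl)ethyl]oxan-4-yl]-6-methoxyphenyl}ethan-1-one F5. Claisen–Schmidt condensation of F5 with unprotected 4-hydroxybenzaldehyde (50% aq. KOH, EtOH, rt) then gives 24, so the chalcone never meets acid.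

**Further compounds**
F1 | step 6 | ethyl (5S)-5-hydroxy-7-[4-(MOMO)phenyl]hept-2-ynoate | CCOC(=O)C#CC[C@@H](O)CCc1ccc(OCOC)cc1
F2 | step 6 | (6S)-4-[4-methoxy-2,6-bis(MOMO)phenyl]-6-{2-[4-(MOMO)phenyl]ethyl}-5,6-dihydro-2H-pyran-2-one | COc1cc(OCOC)c(C2=CC(=O)O[C@@H](CCc3ccc(OCOC)cc3)C2)c(OCOC)c1
F3 | step 10 | (2S,4R,6S)-4-[3-bromo-4-methoxy-2,6-bis(MOMO)phenyl]-2-[4-(MOMO)phenyl]-6-{2-[4-(MOMO)phenyl]ethyl}oxane | COc1cc(OCOC)c([C@@H]2C[C@H](CCc3ccc(OCOC)cc3)O[C@H](c3ccc(OCOC)cc3)C2)c(OCOC)c1Br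
F4 | step 11 | 1-{6-methoxy-2,4-bis(MOMO)-3-[(2S,4R,6S)-2-[4-(MOMO)phenyl]-6-{2-[4-(MOMO)phenyl]ethyl}oxan-4-yl]phenyl}ethan-1-one | COc1cc(OCOC)c([C@@H]2C[C@H](CCc3ccc(OCOC)cc3)O[C@H](c3ccc(OCOC)cc3)C2)c(OCOC)c1C(C)=O
F5 | step 11 | 1-{2,4-dihydroxy-3-[(2S,4R,6S)-2-(4-hydroxyphenyl)-6-[2-(4-hydroxyphenyl)ethyl]oxan-4-yl]-6-methoxyphenyl}ethan-1-one | COc1cc(O)c([C@@H]2C[C@H](CCc3ccc(O)cc3)O[C@H](c3ccc(O)cc3)C2)c(O)c1C(C)=O
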